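## The problem

Compound 21 is a 1-aryl-1,2-dihydronaphthalene built from two caffeate units. Ring A is the fused 6,7-dihydroxybenzo ring, ring B the partly saturated carbocycle C1–C4, and ring C the 3,4-dihydroxyphenyl group on C1. C2 carries a free carboxyl, C3 carries a carboxyl esterified by the hydroxyl of (S)-malic acid, and the C3=C4 bond is conjugated with ring A.

There are three stereocentres: C1 (R), C2 (S, trans to the C1 aryl group) and the malate carbon (S). The malate carbon comes from the chiral pool but is too remote to control the ring, so C1 has to be set absolutely. C2 is α to a carboxyl and allylic, hence epimerisable, and can be set relative to C1 because the trans arrangement is the more stable one.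

The two ring carboxyls must stay distinct throughout, because only the C3 carboxyl bears the malate. The fragile groups are the two catechols (oxidation, above all in base), the acyl malate (β-elimination to a fumarate, acyl cleavage), the C3=C4 bond (hydrogenation, migration, aromatisation) and C2–H.

The enabling feature is that the C2–C3 bond joins two carbons that are each α to a carboxyl, so one of them must react with inverted polarity. Because C3=C4 is attached to ring A, C3 and C4 can come from an arylpropiolate on ring A. Its α-carbon C3 becomes an electrophile once a phosphine has added to C4, and a malonate carbon at C2 can then close ring B.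

## Retrosynthesis

**21 from 20.** All protecting groups of 20 (three tert-butyl esters, two catechol acetonides) are acid-labile, so the last step needs only aqueous acid. No base, oxidant or hydrogenation meets the free catechols, the acyl malate or the C3=C4 bond.

**20 from 17.** The extra C2 carboxyl of 17 has to go and C2 has to be set. Decarboxylating a free C2 malonic acid after global deprotection would deliver the proton to the face away from the pseudoaxial C1 aryl group. That would favour the cis acid, which cannot be corrected at the free-acid stage. The two C2 esters of 17 are therefore different: a 2-(trimethylsilyl)ethyl ester that fluoride removes alone, and a tert-butyl ester that stays. After loss of CO2, the C2–H of the remaining ester is acidic enough for an amidine base to equilibrate it to the trans isomer 20, via the non-isolated 18 and 19. The forward step must spare the acyl malate.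

**17 from 16 (key disconnection).** Cutting C2–C3 opens ring B and leaves 16, a diarylmethyl malonate whose ring A carries the propiolate ester of the malate. The neighbouring cuts were weighed against it:
- C1–C8a (cationic closure) leaves C2 and the carboxyl differentiation unsolved.
- C3–C4 (condensation) needs a strong base next to the malate.

The C2–C3 cut keeps the malate on the C3 carboxyl from the start and creates no stereocentre of consequence. The forward reaction needs a nucleophilic phosphine to reverse the polarity of the ynoate; a plain base would send the malonate to C4 and give an indane.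

**16 from 12 and 15.** The aryl–alkyne bond (C4a–C4) is cut by a Sonogashira disconnection into aryl iodide 12 and propiolate 15. Compound 15 comes from the chiral pool (13, via 14) by two esterifications that do not touch the stereocentre. An iodide is chosen because propiolate esters couple cleanly only at room temperature, and mild conditions are also needed because 16 is prone to base-induced closure.

**12 from 10 from 9.** The malonate is made by C-acylation of the ester enolate (11) of 10 with a chloroformate. This gives the unsymmetrical malonate without sending an E/Z mixture of an unsymmetrical alkylidene malonate through the asymmetric step. The iodide 10 comes from bromide 9 by halogen exchange, because bromine is the halogen that the aromatic substitution and the rhodium step handle best.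

**9 from 4 and 8.** The C1–ring C bond is cut by a catalytic asymmetric conjugate arylation of cinnamate 4 with boronic acid 8. This is the best-precedented way to a 3,3-diarylpropanoate and sets C1. The ortho bromine makes the two aryl groups different and later becomes the alkyne handle.

**4 from 1, and 8 from 5.** Aldehyde 1 is protected as acetonide 2, brominated to 3 and olefinated to 4. Bromocatechol 5 is protected as 6 and converted through aryllithium 7 into 8.

## Roads not taken

**Alternative 1:** Here C2–C3 and C1–C4 are made together by a sensitised head-to-head [2+2] photodimerisation of the tethered dicaffeate A1 to the truxinate A2, with the tether enantiomer chosen for the required configuration at C2. The C1–C4 bond is later broken again by oxidation of the freed catechols, giving a bis-quinone methide that closes ring B and tautomerises to the C3=C4 olefin.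
- Merits: two identical cheap halves; tethered cinnamate photodimerisations are reliable; the configuration at C2 comes from the tether without a catalyst and needs no later equilibration. In that respect it is better than the chosen plan.
- Weak points: the two carboxyls of A2 are equivalent, so the malate must be put on C3 selectively after ring B exists, and C3 is the less reactive, conjugated acid. The ring opening needs an oxidant on free catechols, and the dihydronaphthalene formed is itself easily oxidised to a naphthalene. C1 is created in a quinone methide closure controlled only by C2. Tether removal, deprotection, oxidation and differentiation add steps.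
- Comparison: the chosen plan has the malate in place before ring closure and exposes free catechols only to acid. It pays for this with an equilibration at C2.

**Alternative 2:** Here C1–C2 and C1–C8a are cut, with the ring C aldehyde A4 as a one-carbon link. The boron enolate of imide A3 adds to A4, and acid then ionises the benzylic aldolate so that ring A closes on C1 to give A5.
- Merits: convergent, two bonds and ring B in one flask. C2 is set by the auxiliary and C1 relative to it. The carboxyls are differentiated (imide at C2, allyl ester at C3). For C2 this is more direct than the chosen plan.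
- Weak points: the aldolate can simply dehydrate to a bis-arylidene succinate, which loses C2. The four benzyl ethers cannot be removed by hydrogenolysis without saturating C3=C4, so a Lewis acid would have to act beside the acyl malate. The auxiliary must be cleaved by peroxide before the malate is attached, which forces several protecting-group exchanges at the end. The auxiliary is stoichiometric.
- Comparison: the chosen plan sets against the better C2 control of A5 a catalytic step for C1, an acid-only end game and no exchange of ester groups after ring closure.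

**Alternative 3:** Here C1–C2 and C3–C4 are cut by a photoenolisation Diels–Alder reaction. Irradiation of aldehyde A6 with a chiral titanium diolate gives a hydroxy-ortho-quinodimethane that adds to the fumarate A7, forming A8. Dehydration of the C4 hydroxyl later gives C3=C4.
- Merits: the shortest access to ring B. C1 and C2 are set together and trans. The C3 carboxyl arrives as an activated imide, ready for the malate. In convergence and in C2 control it would surpass the chosen plan if it works.
- Weak points: the photoenol carries an aryl group on the diene terminus, a pattern for which dienol geometry and facial control by the Lewis acid are not established. The orientation of the unsymmetrical A7 must be controlled. The imide must be exchanged for a hindered secondary α-hydroxy ester under conditions that invite β-elimination.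
- Comparison: the chosen plan puts its unprecedented step where no stereocentre is at stake and leaves C1 to a well-established catalytic arylation.

Key step: step 12

Assumption: in the protected triester the (1R,2S)-trans isomer, with the C1 aryl group and the C2 ester both pseudoaxial, is taken to be the more stable C2 epimer, and the chiral diene of step 6 is taken to show its usual facial preference for (E)-3-arylacrylates (its mirror image is used if the preference proves opposite).

## Route

Step 1
Reactants: 1 3,4-dihydroxybenzaldehyde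
Product: 2 2,2-dimethyl-1,3-benzodioxole-5-carbaldehyde
Conditions: 2,2-dimethoxypropane, TsOH (cat.), toluene, reflux, MeOH removed over 4 Å sieves
Reagents that add atoms: 2,2-dimethoxypropane, COC(C)(C)OC
Why: Acid-catalysed transketalisation of the catechol; continuous removal of methanol drives the sluggish ketalisation of this electron-poor catechol. The acetonide withstands base, organometallics and fluoride and falls only in the last step.

Step 2
Reactants: 2 2,2-dimethyl-1,3-benzodioxole-5-carbaldehyde
Product: 3 6-bromo-2,2-dimethyl-1,3-benzodioxole-5-carbaldehyde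
Conditions: Br2, NaOAc, AcOH, rt
Reagents that add atoms: bromine, BrBr
Why: Electrophilic aromatic bromination goes para to a ring oxygen and ortho to the formyl group (C6), as with other 3,4-dialkoxybenzaldehydes; NaOAc traps HBr so that the acetonide survives.

Step 3
Reactants: 3 6-bromo-2,2-dimethyl-1,3-benzodioxole-5-carbaldehyde
Product: 4 tert-butyl (E)-3-(6-bromo-2,2-dimethyl-1,3-benzodioxol-5-yl)prop-2-enoate
Conditions: Ph3P=CHCO2t-Bu, toluene, 80 °C
Reagents that add atoms: (tert-butoxycarbonylmethylene)triphenylphosphorane, CC(C)(C)OC(=O)C=P(c1ccccc1)(c1ccccc1)c1ccccc1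
Why: Wittig olefination with a stabilised ylide gives the (E)-enoate; the tert-butyl ester resists the aqueous base of step 6.

Step 4
Reactants: 5 4-bromocatechol
Product: 6 5-bromo-2,2-dimethyl-1,3-benzodioxole
Conditions: 2,2-dimethoxypropane, TsOH (cat.), toluene, reflux
Reagents that add atoms: 2,2-dimethoxypropane, COC(C)(C)OC
Why: Acid-catalysed ketalisation of an electron-rich catechol, a routine protection.

Step 5
Reactants: 6 5-bromo-2,2-dimethyl-1,3-benzodioxole
Product: 8 (2,2-dimethyl-1,3-benzodioxol-5-yl)boronic acid, via aryllithium 7 (not isolated)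
Conditions: n-BuLi, THF, −78 °C; B(Oi-Pr)3, −78 °C to rt; aq NH4Cl
Reagents that add atoms: triisopropyl borate, CC(C)OB(OC(C)C)OC(C)C; water, O
Why: Bromine–lithium exchange and borylation of the aryllithium; the nearly neutral work-up hydrolyses the borate and keeps the acetonide.

Step 6
Reactants: 4 tert-butyl (E)-3-(6-bromo-2,2-dimethyl-1,3-benzodioxol-5-yl)prop-2-enoate; 8 (2,2-dimethyl-1,3-benzodioxol-5-yl)boronic acid
Product: 9 tert-butyl (3R)-3-(6-bromo-2,2-dimethyl-1,3-benzodioxol-5-yl)-3-(2,2-dimethyl-1,3-benzodioxol-5-yl)propanoate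
Conditions: [RhCl(C2H4)2]2 (2.5 mol %), enantiopure 2,5-diphenylbicyclo[2.2.2]octa-2,5-diene (5.5 mol %, enantiomer giving Si-face arylation), KOH (0.5 equiv), 1,4-dioxane/H2O 10:1, 50 °C
Reagents that add atoms: none
Why: Rhodium-catalysed asymmetric 1,4-addition of an arylboronic acid to an (E)-3-arylacrylate ester: the aryl–rhodium species held by the C2-symmetric diene inserts the enoate on one face and the rhodium enolate is hydrolysed. The ligand sets the future C1 by delivering the ring C aryl group to the Si face of the β-carbon, which gives (R); the aryl bromide is inert to monovalent rhodium under these conditions.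

Step 7
Reactants: 9 tert-butyl (3R)-3-(6-bromo-2,2-dimethyl-1,3-benzodioxol-5-yl)-3-(2,2-dimethyl-1,3-benzodioxol-5-yl)propanoate
Product: 10 tert-butyl (3R)-3-(6-iodo-2,2-dimethyl-1,3-benzodioxol-5-yl)-3-(2,2-dimethyl-1,3-benzodioxol-5-yl)propanoate
Conditions: CuI (10 mol %), NaI (2 equiv), trans-N,N'-dimethylcyclohexane-1,2-diamine (20 mol %), 1,4-dioxane, 110 °C
Reagents that add atoms: sodium iodide, [Na+].[I-]
Why: Copper-catalysed aromatic Finkelstein reaction, driven by the low solubility of NaBr in dioxane; it is done on the mono-ester, before an acidic C–H is present, and gives the iodide needed for a room-temperature coupling in step 11.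

Step 8
Reactants: 10 tert-butyl (3R)-3-(6-iodo-2,2-dimethyl-1,3-benzodioxol-5-yl)-3-(2,2-dimethyl-1,3-benzodioxol-5-yl)propanoate
Product: 12 1-tert-butyl 3-[2-(trimethylsilyl)ethyl] 2-[(R)-(6-iodo-2,2-dimethyl-1,3-benzodioxol-5-yl)(2,2-dimethyl-1,3-benzodioxol-5-yl)methyl]propanedioate (both epimers at the malonate carbon), via lithium enolate 11 (not isolated)
Conditions: LiN(i-Pr)2 (2.2 equiv), THF, −78 °C; ClCO2CH2CH2SiMe3, −78 to −30 °C; aq NH4Cl
Reagents that add atoms: 2-(trimethylsilyl)ethyl chloroformate, C[Si](C)(C)CCOC(Cl)=O
Why: Claisen-type C-acylation of a lithium ester enolate with a chloroformate; the second equivalent of base takes up the more acidic malonate as it forms. C1 is not acidic and keeps its configuration, and the malonate carbon forms as both epimers, which does not matter because it is deprotonated in step 12.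

Step 9
Reactants: 13 (S)-malic acid
Product: 14 di-tert-butyl (2S)-2-hydroxybutanedioate
Conditions: t-BuOC(=NH)CCl3 (3 equiv), THF/cyclohexane, rt
Reagents that add atoms: tert-butyl 2,2,2-trichloroacetimidate, CC(C)(C)OC(=N)C(Cl)(Cl)Cl
Why: Carboxylic acids are tert-butylated by the trichloroacetimidate without added acid, whereas the secondary alcohol is not; the stereocentre is not involved.

Step 10
Reactants: 14 di-tert-butyl (2S)-2-hydroxybutanedioate
Product: 15 di-tert-butyl (2S)-2-(prop-2-ynoyloxy)butanedioate
Conditions: propiolic acid, DCC, DMAP (5 mol %), CH2Cl2, −20 to 0 °C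
Reagents that add atoms: propiolic acid, C#CC(=O)O
Why: Steglich esterification at low temperature; the malate C–O bond is not broken, so the (S) configuration is retained.

Step 11
Reactants: 12 1-tert-butyl 3-[2-(trimethylsilyl)ethyl] 2-[(R)-(6-iodo-2,2-dimethyl-1,3-benzodioxol-5-yl)(2,2-dimethyl-1,3-benzodioxol-5-yl)methyl]propanedioate; 15 di-tert-butyl (2S)-2-(prop-2-ynoyloxy)butanedioate
Product: 16 di-tert-butyl (2S)-2-{[3-(6-{(1R)-3-tert-butoxy-1-(2,2-dimethyl-1,3-benzodioxol-5-yl)-3-oxo-2-{[2-(trimethylsilyl)ethoxy]carbonyl}propyl}-2,2-dimethyl-1,3-benzodioxol-5-yl)prop-2-ynoyl]oxy}butanedioate (both epimers at the malonate carbon)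
Conditions: PdCl2(PPh3)2 (5 mol %), CuI (10 mol %), i-Pr2NEt (2 equiv), THF, rt, slow addition of 15 (2 equiv)
Reagents that add atoms: none
Why: Sonogashira coupling of an aryl iodide with a propiolate ester at room temperature. The hindered tertiary amine cannot add to the ynoate and is too weak to deprotonate the malonate, so neither consumption of 15 nor base-induced closure of 16 should compete.

Step 12
Reactants: 16 di-tert-butyl (2S)-2-{[3-(6-{(1R)-3-tert-butoxy-1-(2,2-dimethyl-1,3-benzodioxol-5-yl)-3-oxo-2-{[2-(trimethylsilyl)ethoxy]carbonyl}propyl}-2,2-dimethyl-1,3-benzodioxol-5-yl)prop-2-ynoyl]oxy}butanedioate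
Product: 17 2-tert-butyl 2-[2-(trimethylsilyl)ethyl] 3-[(2S)-1,4-di-tert-butoxy-1,4-dioxobutan-2-yl] (1R)-1-(2,2-dimethyl-1,3-benzodioxol-5-yl)-6,7-(isopropylidenedioxy)-1,2-dihydronaphthalene-2,2,3-tricarboxylate (both C2 epimers)
Conditions: PPh3 (20 mol %), AcOH (20 mol %), NaOAc (20 mol %), degassed toluene, 90 °C
Reagents that add atoms: none
Why: Proposed new method: PPh3 adds to C4 of the ynoate (the carbon β to the ester), the zwitterion is protonated by the malonate C2–H with AcOH/NaOAc as relay, and the C2 enolate attacks C3 of the vinylphosphonium ion, the carbon β to phosphorus, to give an ylide at C4; protonation at C4, loss of the now acidic C3–H and expulsion of PPh3 leave the C3=C4 bond and return the catalyst. The closest known reaction type is the phosphine-catalysed α-addition of 1,3-dicarbonyl and NH pronucleophiles to propiolates and arylpropiolates between two molecules; the ring-forming carbon version is the extension proposed here. Ring B closes by a 6-endo-trig attack on the vinylphosphonium ion (formally an anti-Michael 6-endo-dig closure on the ynoate), which takes C3 and C4 both into the ring. The selectivity needed is C3 over C4: the phosphine bound at C4 blocks the 5-exo conjugate addition that a base would cause, the aryl group on C4 leaves no γ-hydrogen so no allenoate and no γ-addition can arise, and no base stronger than acetate is present. The new C2 centre is quaternary and forms without control as both epimers, which is of no consequence because it is made planar again in step 13; C1 is not acidic and is untouched. The malonate, with one small 2-(trimethylsilyl)ethyl ester, should be acidic enough to protonate the zwitterion.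

Step 13
Reactants: 17 2-tert-butyl 2-[2-(trimethylsilyl)ethyl] 3-[(2S)-1,4-di-tert-butoxy-1,4-dioxobutan-2-yl] (1R)-1-(2,2-dimethyl-1,3-benzodioxol-5-yl)-6,7-(isopropylidenedioxy)-1,2-dihydronaphthalene-2,2,3-tricarboxylate
Product: 20 2-tert-butyl 3-[(2S)-1,4-di-tert-butoxy-1,4-dioxobutan-2-yl] (1R,2S)-1-(2,2-dimethyl-1,3-benzodioxol-5-yl)-6,7-(isopropylidenedioxy)-1,2-dihydronaphthalene-2,3-dicarboxylate, via tetrabutylammonium carboxylate 18 (not isolated), via C2-epimeric ester 19 (not isolated)
Conditions: Bu4NF (1.5 equiv), THF, 0 to 40 °C; then DBU (0.2 equiv), rt; aq NH4Cl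
Reagents that add atoms: none
Why: Fluoride attacks silicon and fragments the 2-(trimethylsilyl)ethyl ester; carboxylate 18 loses CO2 to an ester dienolate stabilised through C3=C4, which is protonated at C2 (fluoride ester cleavage and decarboxylation of a malonic half-ester). Kinetic protonation is expected on the face away from the pseudoaxial C1 aryl group (cis), so DBU equilibrates the acidic C2–H of 19 to the trans (1R,2S) ester, in which the C1 aryl group and the C2 ester are both pseudoaxial; C2 is thus set by C1 under thermodynamic control. The malate α-hydrogens are far less acidic than C2–H, so catalytic base should not cause β-elimination.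

Step 14
Reactants: 20 2-tert-butyl 3-[(2S)-1,4-di-tert-butoxy-1,4-dioxobutan-2-yl] (1R,2S)-1-(2,2-dimethyl-1,3-benzodioxol-5-yl)-6,7-(isopropylidenedioxy)-1,2-dihydronaphthalene-2,3-dicarboxylate
Product: 21 (1R,2S)-3-{[(1S)-1,2-dicarboxyethoxy]carbonyl}-1-(3,4-dihydroxyphenyl)-6,7-dihydroxy-1,2-dihydronaphthalene-2-carboxylic acid
Conditions: CF3CO2H/H2O 9:1, rt, under argon
Reagents that add atoms: none
Why: Acidolysis of the three tert-butyl esters and hydrolysis of the two catechol acetonides in one operation. No base is present, so the acyl malate, the trans C2 centre (the stable epimer) and the catechols are not endangered.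

## Compound list

1 | 3,4-dihydroxybenzaldehyde | O=Cc1ccc(O)c(O)c1 | starting material
2 | 2,2-dimethyl-1,3-benzodioxole-5-carbaldehyde | O=Cc1ccc2OC(C)(C)Oc2c1 | intermediate
3 | 6-bromo-2,2-dimethyl-1,3-benzodioxole-5-carbaldehyde | O=Cc1cc2OC(C)(C)Oc2cc1Br | intermediate
4 | tert-butyl (E)-3-(6-bromo-2,2-dimethyl-1,3-benzodioxol-5-yl)prop-2-enoate | CC(C)(C)OC(=O)/C=C/c1cc2OC(C)(C)Oc2cc1Br | intermediate
5 | 4-bromocatechol | Oc1ccc(Br)cc1O | starting material
6 | 5-bromo-2,2-dimethyl-1,3-benzodioxole | CC1(C)Oc2ccc(Br)cc2O1 | intermediate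
7 | (2,2-dimethyl-1,3-benzodioxol-5-yl)lithium | [Li]c1ccc2OC(C)(C)Oc2c1 | intermediate (not isolated)
8 | (2,2-dimethyl-1,3-benzodioxol-5-yl)boronic acid | OB(O)c1ccc2OC(C)(C)Oc2c1 | intermediate
9 | tert-butyl (3R)-3-(6-bromo-2,2-dimethyl-1,3-benzodioxol-5-yl)-3-(2,2-dimethyl-1,3-benzodioxol-5-yl)propanoate | Brc1cc2OC(C)(C)Oc2cc1[C@@H](c1ccc2OC(C)(C)Oc2c1)CC(=O)OC(C)(C)C | intermediate
10 | tert-butyl (3R)-3-(6-iodo-2,2-dimethyl-1,3-benzodioxol-5-yl)-3-(2,2-dimethyl-1,3-benzodioxol-5-yl)propanoate | Ic1cc2OC(C)(C)Oc2cc1[C@@H](c1ccc2OC(C)(C)Oc2c1)CC(=O)OC(C)(C)C | intermediate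
11 | lithium enolate of 10 | Ic1cc2OC(C)(C)Oc2cc1[C@@H](c1ccc2OC(C)(C)Oc2c1)C=C(O[Li])OC(C)(C)C | intermediate (not isolated)
12 | 1-tert-butyl 3-[2-(trimethylsilyl)ethyl] 2-[(R)-(6-iodo-2,2-dimethyl-1,3-benzodioxol-5-yl)(2,2-dimethyl-1,3-benzodioxol-5-yl)methyl]propanedioate, both epimers at the malonate carbon | Ic1cc2OC(C)(C)Oc2cc1[C@@H](c1ccc2OC(C)(C)Oc2c1)C(C(=O)OC(C)(C)C)C(=O)OCC[Si](C)(C)C | intermediate
13 | (S)-malic acid | O=C(O)C[C@H](O)C(=O)O | starting material
14 | di-tert-butyl (2S)-2-hydroxybutanedioate | CC(C)(C)OC(=O)C[C@H](O)C(=O)OC(C)(C)C | intermediate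
15 | di-tert-butyl (2S)-2-(prop-2-ynoyloxy)butanedioate | CC(C)(C)OC(=O)C[C@H](OC(=O)C#C)C(=O)OC(C)(C)C | intermediate
16 | arylpropiolate of 14 with the (R)-diarylmethyl malonate (tert-butyl and 2-(trimethylsilyl)ethyl esters) ortho on ring A, both epimers at the malonate carbon | CC(C)(C)OC(=O)C[C@H](OC(=O)C#Cc1cc2OC(C)(C)Oc2cc1[C@@H](c1ccc2OC(C)(C)Oc2c1)C(C(=O)OC(C)(C)C)C(=O)OCC[Si](C)(C)C)C(=O)OC(C)(C)C | intermediate (precursor of the key step)
17 | (1R)-1-aryl-1,2-dihydronaphthalene-2,2,3-tricarboxylate: C2 tert-butyl and 2-(trimethylsilyl)ethyl esters, C3 ester of 14, 6,7- and 3',4'-acetonides, both C2 epimers | CC(C)(C)OC(=O)C[C@H](OC(=O)C1=Cc2cc3OC(C)(C)Oc3cc2[C@@H](c2ccc3OC(C)(C)Oc3c2)C1(C(=O)OC(C)(C)C)C(=O)OCC[Si](C)(C)C)C(=O)OC(C)(C)C | intermediate (product of the key step)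
18 | tetrabutylammonium C2-carboxylate from 17 | CC(C)(C)OC(=O)C[C@H](OC(=O)C1=Cc2cc3OC(C)(C)Oc3cc2[C@@H](c2ccc3OC(C)(C)Oc3c2)C1(C(=O)OC(C)(C)C)C(=O)[O-])C(=O)OC(C)(C)C.CCCC[N+](CCCC)(CCCC)CCCC | intermediate (not isolated)
19 | (1R)-1-aryl-1,2-dihydronaphthalene-2,3-dicarboxylate, C2 tert-butyl ester, mixture of C2 epimers | CC(C)(C)OC(=O)C[C@H](OC(=O)C1=Cc2cc3OC(C)(C)Oc3cc2[C@@H](c2ccc3OC(C)(C)Oc3c2)C1C(=O)OC(C)(C)C)C(=O)OC(C)(C)C | intermediate (not isolated)
20 | (1R,2S)-trans-1-aryl-1,2-dihydronaphthalene-2,3-dicarboxylate: C2 tert-butyl ester, C3 ester of 14, 6,7- and 3',4'-acetonides | CC(C)(C)OC(=O)C[C@H](OC(=O)C1=Cc2cc3OC(C)(C)Oc3cc2[C@@H](c2ccc3OC(C)(C)Oc3c2)[C@@H]1C(=O)OC(C)(C)C)C(=O)OC(C)(C)C | intermediate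
21 | (1R,2S)-3-{[(1S)-1,2-dicarboxyethoxy]carbonyl}-1-(3,4-dihydroxyphenyl)-6,7-dihydroxy-1,2-dihydronaphthalene-2-carboxylic acid | O=C(O)C[C@H](OC(=O)C1=Cc2cc(O)c(O)cc2[C@@H](c2ccc(O)c(O)c2)[C@@H]1C(=O)O)C(=O)O | target

## Step count and risks

Total: 14 steps. Longest linear sequence: 10 steps (steps 1, 2, 3, 6, 7, 8, 11, 12, 13, 14).

**Step 12 (key step, proposed new method).** The most likely failure is slow addition of the phosphine to C4, which is flanked by the bulky ortho substituent of ring A. Closure would then stall, or the slow background conjugate addition to C4 would take over; a sluggish proton transfer from the hindered malonate would have the same effect. The fallback uses known chemistry and sets out from 12 and 15. The known intermolecular PPh3-catalysed α-addition of the malonate 12 to the terminal propiolate 15 (PPh3 cat., toluene, 80 °C) gives the α-(malonyl)acrylate F1, in which the C2–C3 bond already exists. An intramolecular Heck reaction of its aryl iodide (Pd(OAc)2, PPh3, Ag2CO3, MeCN, 80 °C) then joins C4 to ring A. This is a 6-endo closure, favoured because the aryl group adds to the unsubstituted acrylate terminus and the 5-exo mode would create two adjacent quaternary carbons. β-Hydride elimination gives 17, where the route is rejoined.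

**Step 11.** The propiolate may be lost by conjugate addition and oligomerisation faster than its copper acetylide transmetallates, or the product may begin to close under the amine. The fallback sets out from 12 and builds the ynoate in stages:
- Sonogashira coupling with ethynyltrimethylsilane (PdCl2(PPh3)2, CuI, Et3N) gives the silylalkyne F2.
- K2CO3 in methanol gives the terminal alkyne F3.
- Double deprotonation with LiN(i-Pr)2 (malonate, then alkyne) and quenching with CO2 at −78 °C gives the arylpropiolic acid F4. The hindered malonate enolate does not retain CO2, and the carboxylate is no acceptor for it.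
- Steglich esterification of F4 with 14 (EDC, DMAP) returns to the route at 16.

**Step 13.** Fluoride or DBU may cause β-elimination of the malate from the C3 ester or migration of the C3=C4 bond, or the equilibration may stop short. The fallback avoids base altogether and sets out from 17. CF3CO2H/H2O removes all esters and acetonides to give the C2 malonic acid F5. Warming in aqueous dioxane (70 °C) decarboxylates it to 21 together with its C2 epimer F6, and 21 is isolated by reversed-phase chromatography. The cost is the loss of stereocontrol at C2.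

**Step 6.** The ortho bromine may slow insertion so far that protodeboronation of 8 wins, or the facial selectivity may be eroded. The fallback replaces the catalyst by a chiral auxiliary and sets out from 3:
- Doebner condensation of 3 with malonic acid (pyridine, piperidine) gives the cinnamic acid F7.
- N-Acylation of (S)-4-phenyl-1,3-oxazolidin-2-one (pivaloyl chloride, Et3N, LiCl) gives the imide F8.
- The Grignard reagent F9 (from 6 and Mg) adds with CuBr·SMe2 at −40 °C, on the face away from the phenyl group of the chelated imide, to give the (3R) adduct F10.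
- LiOH/H2O2 cleaves the auxiliary to the acid F11.
- tert-Butyl 2,2,2-trichloroacetimidate converts F11 into 9, where the route is rejoined.

## Further compounds

F1 | step 12 | 1-tert-butyl 3-[2-(trimethylsilyl)ethyl] 2-[(6-iodo-2,2-dimethyl-1,3-benzodioxol-5-yl)(2,2-dimethyl-1,3-benzodioxol-5-yl)methyl]-2-(3-{[(2S)-1,4-di-tert-butoxy-1,4-dioxobutan-2-yl]oxy}-3-oxoprop-1-en-2-yl)propanedioate (diarylmethyl carbon as in 12, both malonate epimers) | Ic1cc2OC(C)(C)Oc2cc1[C@@H](c1ccc2OC(C)(C)Oc2c1)C(C(=O)OC(C)(C)C)(C(=O)OCC[Si](C)(C)C)C(=C)C(=O)O[C@@H](CC(=O)OC(C)(C)C)C(=O)OC(C)(C)C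
F2 | step 11 | 1-tert-butyl 3-[2-(trimethylsilyl)ethyl] 2-[(R)-{2,2-dimethyl-6-[(trimethylsilyl)ethynyl]-1,3-benzodioxol-5-yl}(2,2-dimethyl-1,3-benzodioxol-5-yl)methyl]propanedioate | C[Si](C)(C)C#Cc1cc2OC(C)(C)Oc2cc1[C@@H](c1ccc2OC(C)(C)Oc2c1)C(C(=O)OC(C)(C)C)C(=O)OCC[Si](C)(C)C
F3 | step 11 | 1-tert-butyl 3-[2-(trimethylsilyl)ethyl] 2-[(R)-(6-ethynyl-2,2-dimethyl-1,3-benzodioxol-5-yl)(2,2-dimethyl-1,3-benzodioxol-5-yl)methyl]propanedioate | C#Cc1cc2OC(C)(C)Oc2cc1[C@@H](c1ccc2OC(C)(C)Oc2c1)C(C(=O)OC(C)(C)C)C(=O)OCC[Si](C)(C)C
F4 | step 11 | 3-(6-{(1R)-3-tert-butoxy-1-(2,2-dimethyl-1,3-benzodioxol-5-yl)-3-oxo-2-{[2-(trimethylsilyl)ethoxy]carbonyl}propyl}-2,2-dimethyl-1,3-benzodioxol-5-yl)prop-2-ynoic acid | OC(=O)C#Cc1cc2OC(C)(C)Oc2cc1[C@@H](c1ccc2OC(C)(C)Oc2c1)C(C(=O)OC(C)(C)C)C(=O)OCC[Si](C)(C)C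
F5 | step 13 | (1R)-3-{[(1S)-1,2-dicarboxyethoxy]carbonyl}-1-(3,4-dihydroxyphenyl)-6,7-dihydroxy-1,2-dihydronaphthalene-2,2-dicarboxylic acid | O=C(O)C[C@H](OC(=O)C1=Cc2cc(O)c(O)cc2[C@@H](c2ccc(O)c(O)c2)C1(C(=O)O)C(=O)O)C(=O)O
F6 | step 13 | (1R,2R)-3-{[(1S)-1,2-dicarboxyethoxy]carbonyl}-1-(3,4-dihydroxyphenyl)-6,7-dihydroxy-1,2-dihydronaphthalene-2-carboxylic acid (cis C2 epimer of 21) | O=C(O)C[C@H](OC(=O)C1=Cc2cc(O)c(O)cc2[C@@H](c2ccc(O)c(O)c2)[C@H]1C(=O)O)C(=O)O
F7 | step 6 | (E)-3-(6-bromo-2,2-dimethyl-1,3-benzodioxol-5-yl)prop-2-enoic acid | OC(=O)/C=C/c1cc2OC(C)(C)Oc2cc1Br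
F8 | step 6 | (4S)-3-[(E)-3-(6-bromo-2,2-dimethyl-1,3-benzodioxol-5-yl)prop-2-enoyl]-4-phenyl-1,3-oxazolidin-2-one | O=C(/C=C/c1cc2OC(C)(C)Oc2cc1Br)N1[C@@H](c2ccccc2)COC1=O
F9 | step 6 | (2,2-dimethyl-1,3-benzodioxol-5-yl)magnesium bromide | Br[Mg]c1ccc2OC(C)(C)Oc2c1
F10 | step 6 | (4S)-3-[(3R)-3-(6-bromo-2,2-dimethyl-1,3-benzodioxol-5-yl)-3-(2,2-dimethyl-1,3-benzodioxol-5-yl)propanoyl]-4-phenyl-1,3-oxazolidin-2-one | Brc1cc2OC(C)(C)Oc2cc1[C@@H](c1ccc2OC(C)(C)Oc2c1)CC(=O)N1[C@@H](c2ccccc2)COC1=O
F11 | step 6 | (3R)-3-(6-bromo-2,2-dimethyl-1,3-benzodioxol-5-yl)-3-(2,2-dimethyl-1,3-benzodioxol-5-yl)propanoic acid | Brc1cc2OC(C)(C)Oc2cc1[C@@H](c1ccc2OC(C)(C)Oc2c1)CC(=O)O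
A1 | alternative 1 | 2,3-O-isopropylidene-threitol 1,4-bis[(E)-3-(2,2-dimethyl-1,3-benzodioxol-5-yl)prop-2-enoate] (one enantiomer; tether stereochemistry not shown here or in A2) | CC1(C)Oc2ccc(/C=C/C(=O)OCC3OC(C)(C)OC3COC(=O)/C=C/c3ccc4OC(C)(C)Oc4c3)cc2O1
A2 | alternative 1 | all-trans truxinate bridged by the threitol acetonide tether | CC1(C)Oc2ccc(cc2O1)[C@H]1[C@H](C(=O)OCC3OC(C)(C)OC3COC2=O)[C@@H]2[C@@H]1c1ccc2OC(C)(C)Oc2c1
A3 | alternative 2 | allyl (E)-2-[3,4-bis(benzyloxy)benzylidene]-4-(4-benzyl-2-oxo-1,3-oxazolidin-3-yl)-4-oxobutanoate | C=CCOC(=O)/C(CC(=O)N1[C@H](Cc2ccccc2)COC1=O)=C/c1ccc(OCc2ccccc2)c(OCc2ccccc2)c1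
A4 | alternative 2 | 3,4-bis(benzyloxy)benzaldehyde | O=Cc1ccc(OCc2ccccc2)c(OCc2ccccc2)c1
A5 | alternative 2 | (1R,2S)-trans-1-aryl-1,2-dihydronaphthalene, acyl oxazolidinone at C2, allyl ester at C3, four benzyl ethers | C=CCOC(=O)C1=Cc2cc(OCc3ccccc3)c(OCc3ccccc3)cc2[C@@H](c2ccc(OCc3ccccc3)c(OCc3ccccc3)c2)[C@@H]1C(=O)N1[C@H](Cc2ccccc2)COC1=O
A6 | alternative 3 | 6-[(2,2-dimethyl-1,3-benzodioxol-5-yl)methyl]-2,2-dimethyl-1,3-benzodioxole-5-carbaldehyde | O=Cc1cc2OC(C)(C)Oc2cc1Cc1ccc2OC(C)(C)Oc2c1
A7 | alternative 3 | tert-butyl (E)-4-oxo-4-(2-oxo-1,3-oxazolidin-3-yl)but-2-enoate | CC(C)(C)OC(=O)/C=C/C(=O)N1CCOC1=O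
A8 | alternative 3 | (1R,2S)-1-aryl-4-hydroxytetralin, tert-butyl ester at C2, acyl oxazolidinone at C3 cis to the C4 hydroxyl, two acetonides | O[C@H]1c2cc3OC(C)(C)Oc3cc2[C@@H](c2ccc3OC(C)(C)Oc3c2)[C@H](C(=O)OC(C)(C)C)[C@H]1C(=O)N1CCOC1=O
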